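**Retrosynthetic overview**
1. The strategy rests on the oxolane ring O1–C2(3,4-dihydroxyphenyl)–C3(C9H2OAc)–C4(C7'H2-guaiacyl)–C5, the only ring to be built. It dissects into propargyl alcohol (O1, C5, C4, C7'), a catechol-derived benzylidene malonate (C2, C3, C9) and a guaiacyl iodide.
2. Target ⇐ (Z)-4-arylidene acetate with benzyl-protected phenols (hydrogenation anti to C9 sets C4 and removes the benzyl groups) ⇐ racemic trans alcohol (lipase acetylation selects 2S,3R and installs the acetate).
3. Trans alcohol ⇐ trans 3-ester ⇐ 3,3-diester (Krapcho dealkoxycarbonylation, C3 equilibrated trans to the C2 aryl).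
4. 3,3-Diester ⇐ one-flask oxa-Michael addition, carbopalladation and arylation forming O1–C2, C3–C4 (5-exo-dig, closes the oxolane) and C7'–aryl.
5. The partners come from a Knoevenagel condensation and an O-benzylation.

Key step: step 3

Assumption: every chiral compound before the resolution is a racemate, named and drawn as the enantiomer that is carried on, and the lipase is taken to acylate the (2S,3R) alcohol faster than its mirror image.

**Step 1**
Reactants: 1 3,4-bis(benzyloxy)benzaldehyde; 2 diethyl malonate
Product: 3 diethyl 2-[3,4-bis(benzyloxy)benzylidene]malonate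
Conditions: piperidine (0.1 equiv), AcOH (0.1 equiv), toluene, reflux, Dean–Stark trap
Reagents that add atoms: none
Why: Knoevenagel condensation, in which piperidinium acetate catalysis with azeotropic removal of water should drive the electron-rich aldehyde to the arylidene malonate, and no stereo-element arises because the two ester groups are identical.

**Step 2**
Reactants: 4 4-iodo-2-methoxyphenol
Product: 5 1-(benzyloxy)-4-iodo-2-methoxybenzene
Conditions: BnBr, K2CO3, DMF, rt
Reagents that add atoms: benzyl bromide, BrCc1ccccc1
Why: Williamson ether synthesis, in which the phenoxide is benzylated by SN2 displacement while the aryl iodide is inert to carbonate at room temperature.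

**Step 3**
Reactants: 3 diethyl 2-[3,4-bis(benzyloxy)benzylidene]malonate; 5 1-(benzyloxy)-4-iodo-2-methoxybenzene; 6 propargyl alcohol
Product: 9 diethyl (2R,4Z)-2-[3,4-bis(benzyloxy)phenyl]-4-[4-(benzyloxy)-3-methoxybenzylidene]oxolane-3,3-dicarboxylate (racemate), via lithium prop-2-yn-1-olate 7 (not isolated), via lithium malonate enolate adduct 8 (not isolated)
Conditions: 6, n-BuLi (1 equiv to 6), THF, 0 °C; then 3, 5, PdCl2(PPh3)2 (5 mol %, pre-reduced with n-BuLi, 10 mol %), DMSO–THF, rt
Reagents that add atoms: none
Why: The lithium alkoxide 7 adds reversibly to the benzylidene malonate 3 (oxa-Michael, O1–C2) to give the stabilised enolate 8, while oxidative addition of iodide 5 to zerovalent palladium gives an arylpalladium iodide (divalent palladium) that coordinates the alkyne of 8. The malonate carbon then attacks the activated alkyne anti to palladium in a 5-exo-dig closure that forms C3–C4 and the oxolane ring, and reductive elimination from the resulting vinyl(aryl)palladium forms C7'–aryl and returns zerovalent palladium. The closest known reaction type is the palladium-mediated three-component coupling of propargyl alkoxides, alkylidene malonates and aryl halides to 4-arylidene oxolanes, of which this is a direct application. The only new stereocentre, C2, arises in the reversible alkoxide addition with no chiral element present and is therefore racemic (its descriptor is R here only because the quaternary C3 outranks the aryl group; the spatial arrangement drawn is that of the target), whereas anti carbopalladation followed by stereoretentive reductive elimination fixes the Z alkene with the new aryl group cis to C5. The step needs cyclisation with coupling to outrun direct coupling of the arylpalladium species with the terminal alkyne or the free alkoxide; the doubly stabilised malonate anion held five atoms from the alkyne, the lithium counter-ion and the copper-free, amine-free DMSO medium should secure this.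

**Step 4**
Reactants: 9 diethyl (2R,4Z)-2-[3,4-bis(benzyloxy)phenyl]-4-[4-(benzyloxy)-3-methoxybenzylidene]oxolane-3,3-dicarboxylate (racemate)
Product: 11 ethyl (2S,3S,4Z)-2-[3,4-bis(benzyloxy)phenyl]-4-[4-(benzyloxy)-3-methoxybenzylidene]oxolane-3-carboxylate (racemate; ester trans to the C2 aryl), via cis monoester 10 (not isolated)
Conditions: LiCl, H2O (2 equiv), DMSO, 150 °C, argon; extractive work-up; then NaOEt (0.2 equiv), EtOH, 0 °C to rt, argon
Reagents that add atoms: none
Why: Krapcho dealkoxycarbonylation, in which chloride dealkylates one ethyl ester, loss of CO2 leaves an ester dienolate that water should protonate at its alpha carbon C3 (keeping the aryl-conjugated exocyclic alkene) partly anti to the C2 aryl to give cis ester 10, and the brief catalytic ethoxide equilibration then epimerises C3 to the thermodynamically preferred isomer with the ester trans to the C2 aryl, so that C3 is set from C2 under thermodynamic control.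

**Step 5**
Reactants: 11 ethyl (2S,3S,4Z)-2-[3,4-bis(benzyloxy)phenyl]-4-[4-(benzyloxy)-3-methoxybenzylidene]oxolane-3-carboxylate (racemate)
Product: 12 [(2S,3R,4Z)-2-[3,4-bis(benzyloxy)phenyl]-4-[4-(benzyloxy)-3-methoxybenzylidene]oxolan-3-yl]methanol (racemate)
Conditions: LiAlH4, THF, −20 to 0 °C; aqueous NaOH work-up
Reagents that add atoms: none
Why: Hydride reduction of the ester to the primary alcohol, in which the non-conjugated alkene, the benzyl ethers and the oxolane are inert to LiAlH4 and the fast, cold reduction should leave the C3 configuration untouched (the descriptor changes from S to R only through the priority change at C9).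

**Step 6**
Reactants: 12 [(2S,3R,4Z)-2-[3,4-bis(benzyloxy)phenyl]-4-[4-(benzyloxy)-3-methoxybenzylidene]oxolan-3-yl]methanol (racemate)
Product: 13 [(2S,3R,4Z)-2-[3,4-bis(benzyloxy)phenyl]-4-[4-(benzyloxy)-3-methoxybenzylidene]oxolan-3-yl]methyl acetate (single enantiomer)
Conditions: immobilised Burkholderia cepacia lipase (lipase PS), vinyl acetate (5 equiv), t-BuOMe, 25 °C, stopped at about 45% conversion; chromatography
Reagents that add atoms: vinyl acetate, CC(=O)OC=C
Why: Lipase-catalysed kinetic resolution by irreversible transesterification with vinyl acetate, in which the enzyme distinguishes the C3 stereocentre next to the carbinol carbon so that only the (2S,3R) alcohol should be acylated and separated from the unreacted mirror-image alcohol; no new stereocentre forms, and the step selects the absolute configuration of C2 and C3 and installs the acetate on O9.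

**Step 7**
Reactants: 13 [(2S,3R,4Z)-2-[3,4-bis(benzyloxy)phenyl]-4-[4-(benzyloxy)-3-methoxybenzylidene]oxolan-3-yl]methyl acetate
Product: 14 [(2S,3R,4R)-2-(3,4-dihydroxyphenyl)-4-(4-hydroxy-3-methoxybenzyl)oxolan-3-yl]methyl acetate (CNP0273854.1)
Conditions: H2 (1 atm), 10% Pd/C, EtOAc–EtOH, rt, stopped after uptake of 4 equiv H2
Reagents that add atoms: none
Why: Heterogeneous catalytic hydrogenation with hydrogenolysis, in which H2 should add syn to the face of the C4=C7' alkene opposite the adjacent C3 acetoxymethyl group so that H-4 ends trans and the C7' benzyl group cis to C9 (4R), while the three aryl benzyl ethers are cleaved to the phenols, the acetate is inert, and the neutral medium, low pressure and controlled uptake limit cleavage of the benzylic C2–O1 bond.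

**Compound list**
1 | 3,4-bis(benzyloxy)benzaldehyde | O=Cc1ccc(OCc2ccccc2)c(OCc2ccccc2)c1 | starting material
2 | diethyl malonate | CCOC(=O)CC(=O)OCC | starting material
3 | diethyl 2-[3,4-bis(benzyloxy)benzylidene]malonate | CCOC(=O)C(=Cc1ccc(OCc2ccccc2)c(OCc2ccccc2)c1)C(=O)OCC | intermediate
4 | 4-iodo-2-methoxyphenol | Oc1ccc(I)cc1OC | starting material
5 | 1-(benzyloxy)-4-iodo-2-methoxybenzene | COc1cc(I)ccc1OCc1ccccc1 | intermediate
6 | propargyl alcohol | OCC#C | starting material
7 | lithium prop-2-yn-1-olate (not isolated) | [Li+].[O-]CC#C | intermediate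
8 | lithium enolate of diethyl 2-{[3,4-bis(benzyloxy)phenyl](prop-2-yn-1-yloxy)methyl}malonate (racemate, not isolated) | [Li+].CCOC(=O)C(=C([O-])OCC)[C@H](OCC#C)c1ccc(OCc2ccccc2)c(OCc2ccccc2)c1 | intermediate
9 | diethyl (2R,4Z)-2-[3,4-bis(benzyloxy)phenyl]-4-[4-(benzyloxy)-3-methoxybenzylidene]oxolane-3,3-dicarboxylate (racemate) | CCOC(=O)C1(C(=O)OCC)[C@@H](c2ccc(OCc3ccccc3)c(OCc3ccccc3)c2)OC/C1=C\c1ccc(OCc2ccccc2)c(OC)c1 | intermediate
10 | ethyl (2S,3R,4Z)-2-[3,4-bis(benzyloxy)phenyl]-4-[4-(benzyloxy)-3-methoxybenzylidene]oxolane-3-carboxylate (racemate; cis; not isolated) | CCOC(=O)[C@H]1[C@@H](c2ccc(OCc3ccccc3)c(OCc3ccccc3)c2)OC/C1=C\c1ccc(OCc2ccccc2)c(OC)c1 | intermediate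
11 | ethyl (2S,3S,4Z)-2-[3,4-bis(benzyloxy)phenyl]-4-[4-(benzyloxy)-3-methoxybenzylidene]oxolane-3-carboxylate (racemate; trans) | CCOC(=O)[C@@H]1[C@@H](c2ccc(OCc3ccccc3)c(OCc3ccccc3)c2)OC/C1=C\c1ccc(OCc2ccccc2)c(OC)c1 | intermediate
12 | [(2S,3R,4Z)-2-[3,4-bis(benzyloxy)phenyl]-4-[4-(benzyloxy)-3-methoxybenzylidene]oxolan-3-yl]methanol (racemate) | OC[C@@H]1[C@@H](c2ccc(OCc3ccccc3)c(OCc3ccccc3)c2)OC/C1=C\c1ccc(OCc2ccccc2)c(OC)c1 | intermediate
13 | [(2S,3R,4Z)-2-[3,4-bis(benzyloxy)phenyl]-4-[4-(benzyloxy)-3-methoxybenzylidene]oxolan-3-yl]methyl acetate (single enantiomer) | CC(=O)OC[C@@H]1[C@@H](c2ccc(OCc3ccccc3)c(OCc3ccccc3)c2)OC/C1=C\c1ccc(OCc2ccccc2)c(OC)c1 | intermediate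
14 | [(2S,3R,4R)-2-(3,4-dihydroxyphenyl)-4-(4-hydroxy-3-methoxybenzyl)oxolan-3-yl]methyl acetate | COc1cc(C[C@H]2CO[C@H](c3ccc(O)c(O)c3)[C@H]2COC(C)=O)ccc1O | target

**Step count**
Total steps: 7. Longest linear sequence: 6 steps (steps 1, 3, 4, 5, 6, 7); step 2 is a one-step branch.

**Steps most likely to fail**

Step 6. The enzyme may discriminate poorly between the enantiomers of a primary alcohol whose stereocentre lies one carbon from the reacting oxygen, or it may acylate the mirror-image alcohol faster. Either process would give acetate of low enantiomeric purity. The fallback sets out from racemic alcohol 12. Chemical acetylation (Ac2O, pyridine, catalytic DMAP, CH2Cl2) should give the racemic acetate, that is 13 together with its mirror image [(2R,3S,4Z)-2-[3,4-bis(benzyloxy)phenyl]-4-[4-(benzyloxy)-3-methoxybenzylidene]oxolan-3-yl]methyl acetate F1. Preparative chromatography on a chiral stationary phase (amylose tris(3,5-dimethylphenylcarbamate), hexane–i-PrOH) then separates the two, and the route is rejoined at 13.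

Step 4. The exocyclic C4=C7' alkene may migrate into the ring, into conjugation with the ester, by gamma-protonation of the dienolate in the hot, weakly basic Krapcho medium. This would erase C3 and open a path to furan formation. The fallback sets out from diester 9. Partial saponification (KOH, 1.1 equiv, EtOH–H2O, rt; then HCl) should give the half ester (2R,3R,4Z)-2-[3,4-bis(benzyloxy)phenyl]-4-[4-(benzyloxy)-3-methoxybenzylidene]-3-(ethoxycarbonyl)oxolane-3-carboxylic acid F2 (racemic, C3 epimer mixture, the epimer from attack on the less hindered ester drawn). Heating F2 in toluene at about 100 °C should decarboxylate the malonic half acid through a cyclic transition state to an ester enol that ketonises at C3 in a neutral medium, giving the 10/11 mixture without a free dienolate in hot DMSO. The ethoxide equilibration of step 4 (or, if base proves to cause the migration, chromatographic separation of the trans isomer) then returns the route at 11.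

Step 7. Delivery of H2 to the C4=C7' alkene may show poor facial selectivity, and the C4 epimer would be hard to remove at the polar triphenol stage. Palladium may also open the benzylic C2–O1 or allylic C5–O1 bond by hydrogenolysis. The fallback sets out from acetate 13 and separates the two reductions. Hydrogenation of the alkene alone (H2, 1 atm, 5% Pt/C, EtOAc, rt), which leaves aryl benzyl ethers in place, should give [(2S,3R,4R)-2-[3,4-bis(benzyloxy)phenyl]-4-[4-(benzyloxy)-3-methoxybenzyl]oxolan-3-yl]methyl acetate F3, which is freed from its C4 epimer by chromatography or crystallisation. Catalytic transfer hydrogenolysis (10% Pd/C, 1,4-cyclohexadiene, EtOH, rt) then removes the three benzyl groups under conditions that spare the C2–O1 bond and returns the route at 14.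

The cascade of step 3 is ranked just below these three because its reaction class is established for arylidene malonates and aryl iodides.

**Further compounds**
F1 | step 6 | [(2R,3S,4Z)-2-[3,4-bis(benzyloxy)phenyl]-4-[4-(benzyloxy)-3-methoxybenzylidene]oxolan-3-yl]methyl acetate (mirror image of 13) | CC(=O)OC[C@H]1[C@H](c2ccc(OCc3ccccc3)c(OCc3ccccc3)c2)OC/C1=C\c1ccc(OCc2ccccc2)c(OC)c1
F2 | step 4 | (2R,3R,4Z)-2-[3,4-bis(benzyloxy)phenyl]-4-[4-(benzyloxy)-3-methoxybenzylidene]-3-(ethoxycarbonyl)oxolane-3-carboxylic acid (racemate; major C3 epimer drawn) | CCOC(=O)[C@@]1(C(=O)O)[C@@H](c2ccc(OCc3ccccc3)c(OCc3ccccc3)c2)OC/C1=C\c1ccc(OCc2ccccc2)c(OC)c1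
F3 | step 7 | [(2S,3R,4R)-2-[3,4-bis(benzyloxy)phenyl]-4-[4-(benzyloxy)-3-methoxybenzyl]oxolan-3-yl]methyl acetate | CC(=O)OC[C@@H]1[C@@H](c2ccc(OCc3ccccc3)c(OCc3ccccc3)c2)OC[C@@H]1Cc1ccc(OCc2ccccc2)c(OC)c1
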